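**Retrosynthetic overview**

1. Feature: ring A (C4a, C5, C6, C7, C8, C8a, with oxygen on C5, C7 and C8a) plus the C4 ketone is an acylphloroglucinol, and O1–C2(=O)–C3–C4(=O) is a β-keto lactone. C2 to C8a is therefore one folded 1,3-polycarbonyl chain, which a 3-cyclohexenyl-4-hydroxy-6-(2-oxoalkyl)-2-pyrone can store.
2. Last skeletal bonds: C4a–C5 (Claisen, closes ring A) and then O1–C2 (closes the lactone ring), both from that pyrone; the six MOM ethers are removed afterwards.
3. Pyrone C3–cyclohexene C1 bond: acid-catalysed allylation of a 4-hydroxypyrone by a 1-methylcyclohex-2-en-1-ol, anti to the neighbouring substituent (ring A trans to the later aroyl group).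
4. Cyclohexene ring (formed first): asymmetric Diels–Alder reaction of a 2′-hydroxychalcone with isoprene, then kinetic ketonisation to the cis aryl/aroyl pair. The ketone is carried as a silyl-protected carbinol until the pyrone is attached.
5. C3: enantioselective desymmetrising reduction of the prochiral aryl(prenyl)malonate; C4–C4a bond by addition of the triacetic acid lactone dianion to the derived aldehyde.

Key step: step 20

**Remarks on the chemistry**

- The target is taken in the open keto-lactone form drawn. On its cyclohexene the aroyl group is trans to ring A and cis to the aryl group, and every stereochemical choice below is made for that arrangement.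
- The sense of induction in step 4 is to be established on the first run. The ligand antipode in step 14 is the one expected to give (2S)-24, by analogy with related substrates; the mirror-image ligand is used if the sense proves opposite.
- Carbinol and epoxide centres that are destroyed later (in 11–16 and 28–30) are carried as mixtures and left open in the SMILES.
- MOM = methoxymethyl.

**Route**

Step 1
Reactants: 1 2,4-dihydroxybenzaldehyde
Product: 2 2,4-bis(methoxymethoxy)benzaldehyde
Conditions: MOMCl, i-Pr2NEt, CH2Cl2, 0 °C → reflux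
Reagents that add atoms: chloromethyl methyl ether (MOMCl), COCCl
Why: Williamson-type O-alkylation of both phenols by the reactive α-chloro ether, with a hindered amine base that leaves the aldehyde alone.

Step 2
Reactants: 3 1-(2,4-dihydroxyphenyl)ethan-1-one
Product: 4 1-[2-hydroxy-4-(methoxymethoxy)phenyl]ethan-1-one
Conditions: MOMCl (1.1 equiv), K2CO3, acetone, rt
Reagents that add atoms: chloromethyl methyl ether (MOMCl), COCCl
Why: Selective Williamson etherification of the 4-hydroxyl, because the 2-hydroxyl is held in a hydrogen bond to the acetyl group; the free 2-hydroxyl is kept to bind boron in step 4.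

Step 3
Reactants: 2 2,4-bis(methoxymethoxy)benzaldehyde; 4 1-[2-hydroxy-4-(methoxymethoxy)phenyl]ethan-1-one
Product: 5 (E)-3-[2,4-bis(methoxymethoxy)phenyl]-1-[2-hydroxy-4-(methoxymethoxy)phenyl]prop-2-en-1-one
Conditions: KOH, EtOH/H2O, rt; then dilute HCl to pH 6
Reagents that add atoms: none
Why: Claisen–Schmidt condensation (crossed aldol and dehydration) of the methyl ketone with the non-enolisable aldehyde gives the E-enone, and aryl MOM ethers are stable to hydroxide.

Step 4
Reactants: 5 the 2′-hydroxychalcone; 6 isoprene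
Product: 7 [(1R,6R)-6-[2,4-bis(methoxymethoxy)phenyl]-4-methylcyclohex-3-en-1-yl][2-hydroxy-4-(methoxymethoxy)phenyl]methanone (trans)
Conditions: B(OPh)3 (0.3 equiv), BINOL (0.3 equiv, in the antipode that leads to the 1R,6R adduct), 5 Å MS, PhCF3, 40 °C, sealed tube
Reagents that add atoms: none
Why: Asymmetric Diels–Alder reaction in which the 2′-hydroxy enone is bound to the chiral BINOL borate as a six-membered chelate: the E-alkene gives the trans adduct, isoprene adds "para" (methyl 1,4 to the acyl-bearing carbon) and the ligand shields one enone face, which sets C1 and C6 (6R is the centre that is kept).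

Step 5
Reactants: 7 the trans hydroxy ketone
Product: 8 [(1R,6R)-6-[2,4-bis(methoxymethoxy)phenyl]-4-methylcyclohex-3-en-1-yl][2,4-bis(methoxymethoxy)phenyl]methanone (trans)
Conditions: NaH, MOMCl, DMF, 0 °C
Reagents that add atoms: chloromethyl methyl ether (MOMCl), COCCl
Why: O-alkylation of the sodium phenoxide removes the acidic hydroxyl before enolate chemistry; the trans ketone is the stable epimer, so the base does no harm.

Step 6
Reactants: 8 the trans ketone
Product: 10 [(1S,6R)-6-[2,4-bis(methoxymethoxy)phenyl]-4-methylcyclohex-3-en-1-yl][2,4-bis(methoxymethoxy)phenyl]methanone (cis), via lithium enolate 9 (not isolated)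
Conditions: LiN(i-Pr)2, THF, −78 → −30 °C; then AcOH, THF, −78 °C
Reagents that add atoms: none
Why: Kinetic protonation of an exocyclic enolate: allylic 1,3-strain in the tetrasubstituted enolate forces the neighbouring C6 aryl group axial, so the proton enters C1 from the opposite face and gives the less stable cis aryl/aroyl ketone (the known course of ketonisation of 2-arylcyclohexyl aryl ketone enols), C1 becoming S while C6 is untouched.

Step 7
Reactants: 10 the cis ketone
Product: 11 [(1S,6R)-6-[2,4-bis(methoxymethoxy)phenyl]-4-methylcyclohex-3-en-1-yl][2,4-bis(methoxymethoxy)phenyl]methanol (carbinol epimers)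
Conditions: i-Bu2AlH, CH2Cl2, −78 °C; aq. potassium sodium tartrate
Reagents that add atoms: none
Why: Hydride reduction at −78 °C is faster than enolisation and locks the cis relationship by removing the carbonyl that acidifies C1–H and that would cause elimination next to the allyl cation of step 17; the carbinol centre is not controlled and is erased in step 19.

Step 8
Reactants: 11 the carbinol
Product: 12 tert-butyldimethylsilyl ether of 11
Conditions: TBSOTf, 2,6-lutidine, CH2Cl2, −78 → 0 °C
Reagents that add atoms: tert-butyldimethylsilyl triflate, CC(C)(C)[Si](C)(C)OS(=O)(=O)C(F)(F)F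
Why: Silylation of the hindered secondary alcohol with the reactive silyl triflate gives an ether that withstands selenolate, peroxide and catalytic acid.

Step 9
Reactants: 12 the silyl ether
Product: 13 3,4-epoxide of 12 (both epoxide faces)
Conditions: mCPBA, NaHCO3, CH2Cl2, 0 °C
Reagents that add atoms: 3-chloroperbenzoic acid, OOC(=O)c1cccc(Cl)c1
Why: Prilezhaev epoxidation of the only alkene; facial selectivity is not needed because both epoxides lead to the same allyl cation.

Step 10
Reactants: 13 the epoxide
Product: 16 (4S,5R)-5-[2,4-bis(methoxymethoxy)phenyl]-4-{[2,4-bis(methoxymethoxy)phenyl][(tert-butyldimethylsilyl)oxy]methyl}-1-methylcyclohex-2-en-1-ol, via hydroxy selenide 14 (not isolated), via selenoxide 15 (not isolated)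
Conditions: (PhSe)2, NaBH4, EtOH, reflux; then H2O2 (30 %), THF, 0 °C → rt
Reagents that add atoms: none
Why: Selenolate opens the epoxide at its secondary carbon (SN2) and the selenoxide can only eliminate syn towards the ring CH2, giving the transposed tertiary allylic alcohol, the same epoxide-to-allylic-alcohol sequence that turns limonene oxide into p-mentha-2,8-dien-1-ol.

Step 11
Reactants: 17 2,4-dihydroxyphenylacetic acid
Product: 18 methyl 2-(2,4-dihydroxyphenyl)acetate
Conditions: MeOH, H2SO4 (cat.), reflux
Reagents that add atoms: methanol, CO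
Why: Fischer esterification; in methanol any benzofuranone formed from the 2-hydroxyl is opened to the methyl ester.

Step 12
Reactants: 18 the methyl ester
Product: 19 methyl 2-[2,4-bis(methoxymethoxy)phenyl]acetate
Conditions: MOMCl, i-Pr2NEt, CH2Cl2, 0 °C → rt
Reagents that add atoms: chloromethyl methyl ether (MOMCl), COCCl
Why: O-alkylation of both phenols; the 2-O-MOM group later keeps this oxygen from attacking the C2 carboxyl.

Step 13
Reactants: 19 the arylacetate; 20 dimethyl carbonate; 21 1-bromo-3-methylbut-2-ene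
Product: 23 dimethyl 2-[2,4-bis(methoxymethoxy)phenyl]-2-(3-methylbut-2-en-1-yl)malonate, via sodium malonate enolate 22 (not isolated)
Conditions: NaH, THF, reflux; then 21, DMF, rt → 50 °C
Reagents that add atoms: none
Why: Crossed Claisen C-methoxycarbonylation driven by formation of the stabilised arylmalonate anion, which is then C-alkylated at the primary allylic carbon (SN2) to give the prochiral quaternary malonate.

Step 14
Reactants: 23 the prochiral malonate
Product: 24 methyl (2S)-2-[2,4-bis(methoxymethoxy)phenyl]-2-(hydroxymethyl)-5-methylhex-4-enoate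
Conditions: ZnEt2 (10 mol %), chiral pipecolinol-derived 2,6-bis(aminomethyl)phenol ligand (5 mol %), (EtO)2MeSiH, THF, rt; then pH 7 buffer, MeOH
Reagents that add atoms: none
Why: Catalytic enantioselective desymmetrising hydrosilylation of a malonic ester: the chiral dinuclear zinc hydride reduces one of the two enantiotopic ester groups by telling the aryl from the prenyl flank and stops at the hydroxy ester, which sets the quaternary centre (S).

Step 15
Reactants: 24 the hydroxy ester
Product: 25 methyl (2S)-2-[2,4-bis(methoxymethoxy)phenyl]-2-formyl-5-methylhex-4-enoate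
Conditions: Dess–Martin periodinane, CH2Cl2, 0 °C → rt
Reagents that add atoms: none
Why: Dess–Martin oxidation of the neopentyl primary alcohol; the aldehyde has no α-hydrogen, so the centre cannot epimerise.

Step 16
Reactants: 26 4-hydroxy-6-methyl-2H-pyran-2-one; 25 the aldehyde
Product: 28 methyl (2S)-2-[2,4-bis(methoxymethoxy)phenyl]-2-[1-hydroxy-2-(4-hydroxy-2-oxo-2H-pyran-6-yl)ethyl]-5-methylhex-4-enoate (carbinol epimers), via pyrone dianion 27 (not isolated)
Conditions: LiN(i-Pr)2 (2.2 equiv), THF, −78 → −20 °C; then 25, −78 °C; AcOH, −78 °C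
Reagents that add atoms: none
Why: The dianion of triacetic acid lactone reacts at its more basic C6-methylene carbon with the non-enolisable aldehyde (aldol-type addition), and the cold acidic quench forestalls retro-aldol cleavage; the carbinol centre is erased in step 19.

Step 17
Reactants: 16 the tertiary allylic alcohol; 28 the 4-hydroxypyrone
Product: 29 methyl (2S)-2-[2,4-bis(methoxymethoxy)phenyl]-2-{2-[3-((1R,5R,6R)-5-[2,4-bis(methoxymethoxy)phenyl]-6-{[2,4-bis(methoxymethoxy)phenyl][(tert-butyldimethylsilyl)oxy]methyl}-3-methylcyclohex-2-en-1-yl)-4-hydroxy-2-oxo-2H-pyran-6-yl]-1-hydroxyethyl}-5-methylhex-4-enoate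
Conditions: 10-camphorsulfonic acid (10 mol %), 4 Å MS, CH2Cl2, −20 → 0 °C
Reagents that add atoms: none
Why: Friedel–Crafts-type allylation: acid ionises the tertiary allylic alcohol to the methylcyclohexenyl cation and the enol carbon C3 of the 4-hydroxypyrone attacks its secondary terminus anti to the bulky neighbouring substituent (as in the cannabidiol synthesis from p-menthadienol), which sets C1 of the cyclohexene (R, trans to C6) while O-allyl isomers revert under the acid.

Step 18
Reactants: 29 the silyl ether
Product: 30 the diol: 29 with the benzylic hydroxyl free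
Conditions: HF·pyridine, pyridine, THF, 0 °C → rt
Reagents that add atoms: none
Why: Fluoride cleavage of the silyl ether under buffered, weakly acidic conditions that spare the MOM ethers and avoid alkoxide-driven retro-aldol cleavage of the β-hydroxy ester.

Step 19
Reactants: 30 the diol
Product: 31 methyl (2S)-2-[2,4-bis(methoxymethoxy)phenyl]-2-{2-[3-((1R,5R,6R)-6-[2,4-bis(methoxymethoxy)benzoyl]-5-[2,4-bis(methoxymethoxy)phenyl]-3-methylcyclohex-2-en-1-yl)-4-hydroxy-2-oxo-2H-pyran-6-yl]acetyl}-5-methylhex-4-enoate
Conditions: Dess–Martin periodinane (3 equiv), CH2Cl2, 0 °C → rt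
Reagents that add atoms: none
Why: Dess–Martin oxidation of both secondary alcohols in one operation gives the aryl ketone and the 6-(2-oxoalkyl) side chain under non-basic conditions, so the cis aryl/aroyl centre next to the new ketone is not enolised.

Step 20
Reactants: 31 the 3-cyclohexenyl-4-hydroxy-6-(2-oxoalkyl)-2-pyrone
Product: 34 (3S)-3-[2,4-bis(methoxymethoxy)phenyl]-6-((1R,5R,6R)-6-[2,4-bis(methoxymethoxy)benzoyl]-5-[2,4-bis(methoxymethoxy)phenyl]-3-methylcyclohex-2-en-1-yl)-5,7-dihydroxy-3-(3-methylbut-2-en-1-yl)chromane-2,4-dione, via triketo diester 32 (not isolated), via acylphloroglucinol ester 33 (not isolated)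
Conditions: Mg(OMe)2, MeOH, 55 °C; then AcOH, 0 °C, evaporate; PhMe, 5 Å MS, 90 °C
Reagents that add atoms: none
Why: Proposed new method: methoxide from the magnesium salt opens the pyronate at its lactone carbonyl to the magnesium-chelated triketo diester 32, whose C4a carbanion (between the C4 and C8a carbonyls) attacks the C5 ester carbon in a 6-(enolendo)-exo-trig Claisen condensation, and the trione enolises to acylphloroglucinol 33 (ring A, bond C4a–C5). After neutralisation and removal of methanol the C8a hydroxyl closes the lactone onto the C2 methyl ester (6-exo-trig, bond O1–C2); this closure is deferred to the neutral stage because methoxide would reopen an aryl lactone. The closest known reaction type is the Mg(OMe)2- or KOH-induced ring opening and Claisen recyclisation of 4-hydroxy-6-(2-oxoalkyl)-2-pyrones and 3,5,7-triketo esters to acylphloroglucinols, followed by the ordinary lactonisation of o-hydroxyaryl β-keto esters. No stereocentre is made: C3 is quaternary and non-enolisable and comes unchanged from aldehyde 25. The step needs Claisen closure at C5 in preference to aldol folding (C6 onto C4, which gives a ring that cannot aromatise because C6 carries the cyclohexenyl group and so reverts) and to the second Claisen mode (C8 onto the C2 ester, held back only by the neopentyl position of that ester on C3 beside the ortho-substituted aryl group); it also needs lactonisation by the C8a hydroxyl, which is flanked only by C8–H, and not by the C5 hydroxyl, which is buttressed by the cyclohexenyl group. Retro-Claisen cleavage at C3–C4 and epimerisation next to the aryl ketone are limited by the mild, chelating base and the polyanionic state of the substrate.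

Step 21
Reactants: 34 the hexa-MOM ether
Product: 35 the target, (3S)-3-(2,4-dihydroxyphenyl)-6-[(1R,5R,6R)-6-(2,4-dihydroxybenzoyl)-5-(2,4-dihydroxyphenyl)-3-methylcyclohex-2-en-1-yl]-5,7-dihydroxy-3-(3-methylbut-2-en-1-yl)chromane-2,4-dione
Conditions: ZnBr2, n-PrSH, CH2Cl2, 0 °C, 15 min
Reagents that add atoms: none
Why: Lewis acid-assisted acetal cleavage in which the thiol traps the methoxymethyl cation, so the six aryl MOM ethers fall quickly at 0 °C without protic acid, methanol or water that could open the aryl lactone, hydrate the prenyl group or epimerise the ketone.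

**Compound list**

1 | 2,4-dihydroxybenzaldehyde | O=Cc1ccc(O)cc1O | starting material
2 | 2,4-bis(methoxymethoxy)benzaldehyde | O=Cc1ccc(OCOC)cc1OCOC | intermediate
3 | 1-(2,4-dihydroxyphenyl)ethan-1-one | CC(=O)c1ccc(O)cc1O | starting material
4 | 1-[2-hydroxy-4-(methoxymethoxy)phenyl]ethan-1-one | CC(=O)c1ccc(OCOC)cc1O | intermediate
5 | (E)-3-[2,4-bis(methoxymethoxy)phenyl]-1-[2-hydroxy-4-(methoxymethoxy)phenyl]prop-2-en-1-one | O=C(/C=C/c1ccc(OCOC)cc1OCOC)c1ccc(OCOC)cc1O | intermediate
6 | isoprene (2-methylbuta-1,3-diene) | C=CC(C)=C | starting material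
7 | trans Diels–Alder adduct, (1R,6R), free 2-hydroxyl on the aroyl ring | C1C=C(C)C[C@@H](c2ccc(OCOC)cc2OCOC)[C@@H]1C(=O)c1ccc(OCOC)cc1O | intermediate
8 | trans ketone, (1R,6R), four MOM ethers | C1C=C(C)C[C@@H](c2ccc(OCOC)cc2OCOC)[C@@H]1C(=O)c1ccc(OCOC)cc1OCOC | intermediate
9 | lithium enolate of 8 (exocyclic; aryl-bearing ring carbon unchanged) | [Li]OC(c1ccc(OCOC)cc1OCOC)=C1CC=C(C)C[C@H]1c1ccc(OCOC)cc1OCOC | intermediate
10 | cis ketone, (1S,6R) | C1C=C(C)C[C@@H](c2ccc(OCOC)cc2OCOC)[C@H]1C(=O)c1ccc(OCOC)cc1OCOC | intermediate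
11 | cis carbinol, (1S,6R), carbinol epimers | C1C=C(C)C[C@@H](c2ccc(OCOC)cc2OCOC)[C@H]1C(O)c1ccc(OCOC)cc1OCOC | intermediate
12 | tert-butyldimethylsilyl ether of 11 | C1C=C(C)C[C@@H](c2ccc(OCOC)cc2OCOC)[C@H]1C(O[Si](C)(C)C(C)(C)C)c1ccc(OCOC)cc1OCOC | intermediate
13 | 3,4-epoxide of 12 (both faces) | C1C2OC2(C)C[C@@H](c3ccc(OCOC)cc3OCOC)[C@H]1C(O[Si](C)(C)C(C)(C)C)c1ccc(OCOC)cc1OCOC | intermediate
14 | β-hydroxy selenide (PhSe on the secondary carbon, OH on the methyl-bearing carbon) | C1C([Se]c2ccccc2)C(C)(O)C[C@@H](c2ccc(OCOC)cc2OCOC)[C@H]1C(O[Si](C)(C)C(C)(C)C)c1ccc(OCOC)cc1OCOC | intermediate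
15 | selenoxide of 14 | C1C([Se](=O)c2ccccc2)C(C)(O)C[C@@H](c2ccc(OCOC)cc2OCOC)[C@H]1C(O[Si](C)(C)C(C)(C)C)c1ccc(OCOC)cc1OCOC | intermediate
16 | (4S,5R)-5-aryl-4-[aryl(silyloxy)methyl]-1-methylcyclohex-2-en-1-ol (both C1 epimers) | C1=CC(C)(O)C[C@@H](c2ccc(OCOC)cc2OCOC)[C@H]1C(O[Si](C)(C)C(C)(C)C)c1ccc(OCOC)cc1OCOC | intermediate
17 | 2,4-dihydroxyphenylacetic acid | OC(=O)Cc1ccc(O)cc1O | starting material
18 | methyl 2-(2,4-dihydroxyphenyl)acetate | COC(=O)Cc1ccc(O)cc1O | intermediate
19 | methyl 2-[2,4-bis(methoxymethoxy)phenyl]acetate | COC(=O)Cc1ccc(OCOC)cc1OCOC | intermediate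
20 | dimethyl carbonate | COC(=O)OC | starting material
21 | 1-bromo-3-methylbut-2-ene | CC(C)=CCBr | starting material
22 | sodium enolate of dimethyl 2-[2,4-bis(methoxymethoxy)phenyl]malonate | COC(O[Na])=C(C(=O)OC)c1ccc(OCOC)cc1OCOC | intermediate
23 | dimethyl 2-[2,4-bis(methoxymethoxy)phenyl]-2-(3-methylbut-2-en-1-yl)malonate | COC(=O)C(CC=C(C)C)(C(=O)OC)c1ccc(OCOC)cc1OCOC | intermediate
24 | methyl (2S)-2-[2,4-bis(methoxymethoxy)phenyl]-2-(hydroxymethyl)-5-methylhex-4-enoate | COC(=O)[C@@](CC=C(C)C)(c1ccc(OCOC)cc1OCOC)CO | intermediate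
25 | methyl (2S)-2-[2,4-bis(methoxymethoxy)phenyl]-2-formyl-5-methylhex-4-enoate | COC(=O)[C@@](CC=C(C)C)(c1ccc(OCOC)cc1OCOC)C=O | intermediate
26 | 4-hydroxy-6-methyl-2H-pyran-2-one (triacetic acid lactone) | CC1=CC(O)=CC(=O)O1 | starting material
27 | dilithium dianion of 26 (O4 and C6-methylene) | [Li]CC1=CC(O[Li])=CC(=O)O1 | intermediate
28 | pyrone–aldehyde adduct, (2S), carbinol epimers | COC(=O)[C@@](CC=C(C)C)(c1ccc(OCOC)cc1OCOC)C(O)CC1=CC(O)=CC(=O)O1 | intermediate
29 | coupled pyrone, silyl ether, cyclohexene (1R,5R,6R) | COC(=O)[C@@](CC=C(C)C)(c1ccc(OCOC)cc1OCOC)C(O)CC1=CC(O)=C([C@@H]2C=C(C)C[C@@H](c3ccc(OCOC)cc3OCOC)[C@H]2C(O[Si](C)(C)C(C)(C)C)c2ccc(OCOC)cc2OCOC)C(=O)O1 | intermediate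
30 | coupled pyrone, diol | COC(=O)[C@@](CC=C(C)C)(c1ccc(OCOC)cc1OCOC)C(O)CC1=CC(O)=C([C@@H]2C=C(C)C[C@@H](c3ccc(OCOC)cc3OCOC)[C@H]2C(O)c2ccc(OCOC)cc2OCOC)C(=O)O1 | intermediate
31 | pyrone precursor of the key step | COC(=O)[C@@](CC=C(C)C)(c1ccc(OCOC)cc1OCOC)C(=O)CC1=CC(O)=C([C@@H]2C=C(C)C[C@@H](c3ccc(OCOC)cc3OCOC)[C@H]2C(=O)c2ccc(OCOC)cc2OCOC)C(=O)O1 | intermediate
32 | ring-opened triketo diester (present as its magnesium chelate; keto form written) | COC(=O)[C@@](CC=C(C)C)(c1ccc(OCOC)cc1OCOC)C(=O)CC(=O)CC(=O)C([C@@H]1C=C(C)C[C@@H](c2ccc(OCOC)cc2OCOC)[C@H]1C(=O)c1ccc(OCOC)cc1OCOC)C(=O)OC | intermediate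
33 | acylphloroglucinol methyl ester | COC(=O)[C@@](CC=C(C)C)(c1ccc(OCOC)cc1OCOC)C(=O)c1c(O)cc(O)c([C@@H]2C=C(C)C[C@@H](c3ccc(OCOC)cc3OCOC)[C@H]2C(=O)c2ccc(OCOC)cc2OCOC)c1O | intermediate
34 | hexa(methoxymethyl) ether of the target | CC(C)=CC[C@@]1(c2ccc(OCOC)cc2OCOC)C(=O)Oc2cc(O)c([C@@H]3C=C(C)C[C@@H](c4ccc(OCOC)cc4OCOC)[C@H]3C(=O)c3ccc(OCOC)cc3OCOC)c(O)c2C1=O | intermediate
35 | CNP0157558.3 | CC(C)=CC[C@@]1(c2ccc(O)cc2O)C(=O)Oc2cc(O)c([C@@H]3C=C(C)C[C@@H](c4ccc(O)cc4O)[C@H]3C(=O)c3ccc(O)cc3O)c(O)c2C1=O | target

**Step count and risks**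

Total steps: 21. Longest linear sequence: 14 steps (1, 3–10, 17–21).

Steps most likely to fail:

1. Step 20 (the proposed new method). Ring opening of the hindered 3-substituted pyronate may stall; the triketone carbanion C8 may close onto the C2 ester or methoxide may cleave C3–C4; the lactone may close onto the C5 hydroxyl. Fallback with known chemistry: build ring A and the lactone before the cyclohexene is attached, where the pyrone is 3-unsubstituted as in the precedent and the two ortho hydroxyls are equivalent. It sets out from 28 and 16. 28 is oxidised with Dess–Martin periodinane to the keto pyrone F1. Mg(OMe)2 in MeOH, then AcOH and heat in toluene over 5 Å sieves, gives the 5,7-dihydroxychromanedione F2. Acid-catalysed allylation of F2 by 16 at C6 (camphorsulfonic acid, CH2Cl2; any C8 isomer is separated) gives the silyl ether F3. HF·pyridine gives the alcohol F4, and Dess–Martin oxidation returns to the route at 34.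

2. Step 17. The allyl cation may be intercepted by the side-chain hydroxyl, the prenyl alkene or the electron-rich aryl rings of the elaborate pyrone partner, or conversion may be poor because that partner cannot be used in excess. Fallback: form the C–C bond on the simple pyrone first. It sets out from 16 and 26. The same acid-catalysed allylation with a large excess of 26 gives the pyrone silyl ether F5. Its dianion (LiN(i-Pr)2, 2.2 equiv, THF, −78 °C) is added to aldehyde 25, which returns to the route at 29.

3. Step 21. Once the 2-hydroxyl of the C3 aryl group is free it may attack the lactone carbonyl (translactonisation); the Lewis acid may cyclise the prenyl group; six acetals may not all fall in the short time allowed. Fallback: exchange the protecting groups and free the phenols under buffered fluoride. It sets out from 34. TESOTf and 2,2′-bipyridyl in MeCN convert the aryl MOM ethers (and the two free phenols) into the octakis(triethylsilyl) ether F6, which is isolated. HF·pyridine buffered with pyridine in THF at 0 °C then gives 35.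

**Further compounds**

F1 | step 20 | methyl (2S)-2-[2,4-bis(methoxymethoxy)phenyl]-2-[2-(4-hydroxy-2-oxo-2H-pyran-6-yl)acetyl]-5-methylhex-4-enoate | COC(=O)[C@@](CC=C(C)C)(c1ccc(OCOC)cc1OCOC)C(=O)CC1=CC(O)=CC(=O)O1
F2 | step 20 | (3S)-3-[2,4-bis(methoxymethoxy)phenyl]-5,7-dihydroxy-3-(3-methylbut-2-en-1-yl)chromane-2,4-dione | CC(C)=CC[C@@]1(c2ccc(OCOC)cc2OCOC)C(=O)Oc2cc(O)cc(O)c2C1=O
F3 | step 20 | 6-cyclohexenyl chromanedione with the benzylic tert-butyldimethylsilyl ether | CC(C)=CC[C@@]1(c2ccc(OCOC)cc2OCOC)C(=O)Oc2cc(O)c([C@@H]3C=C(C)C[C@@H](c4ccc(OCOC)cc4OCOC)[C@H]3C(O[Si](C)(C)C(C)(C)C)c3ccc(OCOC)cc3OCOC)c(O)c2C1=O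
F4 | step 20 | 6-cyclohexenyl chromanedione with the free benzylic alcohol | CC(C)=CC[C@@]1(c2ccc(OCOC)cc2OCOC)C(=O)Oc2cc(O)c([C@@H]3C=C(C)C[C@@H](c4ccc(OCOC)cc4OCOC)[C@H]3C(O)c3ccc(OCOC)cc3OCOC)c(O)c2C1=O
F5 | step 17 | 3-cyclohexenyl-4-hydroxy-6-methyl-2H-pyran-2-one with the benzylic tert-butyldimethylsilyl ether | CC1=CC(O)=C([C@@H]2C=C(C)C[C@@H](c3ccc(OCOC)cc3OCOC)[C@H]2C(O[Si](C)(C)C(C)(C)C)c2ccc(OCOC)cc2OCOC)C(=O)O1
F6 | step 21 | octakis(triethylsilyl) ether of the target | CC(C)=CC[C@@]1(c2ccc(O[Si](CC)(CC)CC)cc2O[Si](CC)(CC)CC)C(=O)Oc2cc(O[Si](CC)(CC)CC)c([C@@H]3C=C(C)C[C@@H](c4ccc(O[Si](CC)(CC)CC)cc4O[Si](CC)(CC)CC)[C@H]3C(=O)c3ccc(O[Si](CC)(CC)CC)cc3O[Si](CC)(CC)CC)c(O[Si](CC)(CC)CC)c2C1=O
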